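**Strategy.** Ring A of the target (C4 with axial methyl and equatorial ester, C5–H, C10 methyl) is that of dehydroabietic acid, so ring C is cut away and only ring B is rebuilt. Everything rests on the C8–C9 disconnection. The adjacent C8 tertiary carbinol and chain-bearing C9 of ring B are the retron of an allylsilane adding to a methyl ketone. One Lewis acid step forms C8–C9, closes ring B, sets C8 and C9, and leaves a C11=C12 vinyl handle. Its precursor is a ring A compound. C5 carries a (6S)-1-silyloxy-3-oxobutyl chain, the 6α-oxygen being installed before arene cleavage, and C10 carries an (E)-3-trimethylsilylprop-1-enyl group.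

Key step: step 15

**Numbering.** Ring A = C1–C5, C10. Ring B = C5–C10. The C4 ester carbon is C18. The side chain is C11–C16, with C13 bearing =CH2, C14 bearing OOH, and C16 the butenolide γ-carbon. The β face is the face of the C10 methyl. The target is 4R,5R,6S,8R,9R,10S,14S,16S.

**Design remark.** The 6α-oxygen travels through the ring closure as a non-chelating TBS ether, so no C–H oxidation is needed after the key step. The allylsilane is made by Takai and Negishi steps so that its geometry is E.

**Assumption.** In step 19, (R,R)-ProPhenol/Me2Zn is taken to give the (S)-propargylic carbinol. The antipodal ligand would be used if a Mosher ester check showed the opposite sense.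

**Route**

Step 1
Reactants: 1 dehydroabietic acid
Product: 2 methyl dehydroabietate
Conditions: MeI, K2CO3, DMF, rt
Reagents that add atoms: iodomethane, CI
Why: SN2 O-alkylation of the carboxylate avoids attack at the hindered C18 carbonyl and leaves C4, C5 and C10 untouched.

Step 2
Reactants: 2 methyl dehydroabietate
Product: 3 methyl 7-oxoabieta-8,11,13-trien-18-oate
Conditions: CrO3, AcOH, 40 °C
Reagents that add atoms: chromium trioxide, O=[Cr](=O)=O
Why: Benzylic oxidation with CrO3 takes the only benzylic methylene (C7) to the aryl ketone.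

Step 3
Reactants: 3 methyl 7-oxoabieta-8,11,13-trien-18-oate
Product: 4 methyl 7-hydroxyabieta-8,11,13-trien-18-oate (both C7 epimers)
Conditions: NaBH4, MeOH/THF, 0 °C to rt
Reagents that add atoms: none
Why: Borohydride reduction of the aryl ketone spares the hindered ester, and the C7 configuration is irrelevant because step 4 erases it.

Step 4
Reactants: 4 methyl 7-hydroxyabieta-8,11,13-trien-18-oate
Product: 5 methyl abieta-6,8,11,13-tetraen-18-oate
Conditions: TsOH·H2O (cat.), toluene, reflux, Dean–Stark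
Reagents that add atoms: none
Why: Acid-catalysed E1 dehydration through the C7 benzylic cation can lose a proton only from C6 and gives the conjugated C6=C7 alkene.

Step 5
Reactants: 5 methyl abieta-6,8,11,13-tetraen-18-oate
Product: 6 methyl 6α,7α-epoxyabieta-8,11,13-trien-18-oate
Conditions: mCPBA, NaHCO3, CH2Cl2, 0 °C
Reagents that add atoms: 3-chloroperbenzoic acid, O=C(OO)c1cccc(Cl)c1
Why: Prilezhaev epoxidation of the styrene-type C6=C7 bond occurs from the α face because the axial C4 and C10 methyl groups cover the β face, which sets the C6–O bond α (6R).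

Step 6
Reactants: 6 methyl 6α,7α-epoxyabieta-8,11,13-trien-18-oate
Product: 7 methyl 6α-hydroxyabieta-8,11,13-trien-18-oate
Conditions: H2 (1 atm), Pd/C, EtOAc, Et3N (trace), rt
Reagents that add atoms: none
Why: Catalytic hydrogenolysis breaks only the benzylic C7–O bond of the aryl epoxide, so the C6–O bond and its α configuration are kept.

Step 7
Reactants: 7 methyl 6α-hydroxyabieta-8,11,13-trien-18-oate
Product: 8 methyl 6α-(tert-butyldimethylsilyloxy)abieta-8,11,13-trien-18-oate
Conditions: TBSOTf, 2,6-lutidine, CH2Cl2, 0 °C to rt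
Reagents that add atoms: tert-butyldimethylsilyl triflate, CC(C)(C)[Si](C)(C)OS(=O)(=O)C(F)(F)F
Why: Silylation with the reactive triflate covers the hindered equatorial alcohol with a group that resists oxidants, organometallics and Lewis acid and is a poor β-leaving group.

Step 8
Reactants: 8 methyl 6α-(tert-butyldimethylsilyloxy)abieta-8,11,13-trien-18-oate
Product: 9 ring A diacid (C10 bears CO2H = C9; C5 bears CH(OTBS)CH2CO2H = C6–C8; 4β-Me 4α-CO2Me 5α-H 10β-Me 6S)
Conditions: RuCl3·xH2O (cat.), NaIO4, CCl4/MeCN/H2O, rt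
Reagents that add atoms: sodium periodate, [Na+].[O-]I(=O)(=O)=O; water, O
Why: RuO4-catalysed oxidative degradation of an arene to carboxylic acids keeps the ipso carbons C8 and C9 as CO2H groups on C7 and C10, the neighbouring silyloxy group slows competing benzylic oxidation at C7, and no stereocentre is touched.

Step 9
Reactants: 9 ring A diacid
Product: 10 ring A C9 acid C8 methyl ester
Conditions: MeOH, EDCI·HCl, DMAP (cat.), CH2Cl2, 0 °C to rt
Reagents that add atoms: methanol, CO
Why: Steglich esterification discriminates by steric access, since only the primary-alkyl C8 acyl group is transferred to methanol, and a transient cyclic anhydride would also open at C8 rather than at the C9 carbonyl on quaternary C10.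

Step 10
Reactants: 10 ring A C9 acid C8 methyl ester
Product: 11 ring A C9 primary alcohol (C10–CH2OH)
Conditions: BH3·THF, THF, 0 °C to rt; MeOH
Reagents that add atoms: none
Why: Chemoselective borane reduction of a carboxylic acid through its acyloxyborane leaves both methyl esters and the silyl ether alone.

Step 11
Reactants: 11 ring A C9 primary alcohol
Product: 12 ring A C9 aldehyde (C10–CHO)
Conditions: Dess–Martin periodinane, NaHCO3, CH2Cl2, rt
Reagents that add atoms: none
Why: Dess–Martin oxidation stops at the aldehyde, which has no α-hydrogen and therefore cannot epimerise or enolise.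

Step 12
Reactants: 12 ring A C9 aldehyde
Product: 13 ring A (E)-iodoalkene (C10–C9H=C11H–I)
Conditions: CrCl2, CHI3, THF, 0 °C to rt
Reagents that add atoms: iodoform, IC(I)I
Why: Takai olefination through a geminal dichromium reagent gives the (E)-iodoalkene with bulky aldehydes and tolerates esters, which secures a geometry that an unstabilised ylide would not give.

Step 13
Reactants: 13 ring A (E)-iodoalkene
Product: 14 ring A (E)-allylsilane C8 methyl ester
Conditions: Me3SiCH2MgCl, ZnCl2, THF; Pd(PPh3)4 (cat.), rt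
Reagents that add atoms: (trimethylsilylmethyl)magnesium chloride, C[Si](C)(C)C[Mg]Cl
Why: Negishi coupling of the alkenyl iodide with the silylmethylzinc reagent proceeds with retention of the (E) geometry and, unlike the Grignard reagent itself, spares the esters.

Step 14
Reactants: 14 ring A (E)-allylsilane C8 methyl ester
Product: 16 ring A keto allylsilane (C5: (6S)-1-silyloxy-3-oxobutyl; C10: (E)-3-trimethylsilylprop-1-enyl), via Weinreb amide 15 (not isolated)
Conditions: MeNHOMe·HCl, iPrMgCl, THF, −20 °C; then MeMgBr, 0 °C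
Reagents that add atoms: methylmagnesium bromide, C[Mg]Br; N,O-dimethylhydroxylamine hydrochloride, CNOC.Cl (atoms stay only in 15)
Why: Weinreb ketone synthesis in one flask, in which the magnesium amide attacks only the unhindered C8 ester (the C18 ester on quaternary C4 is inert) and the chelated MeMgBr adduct stops at the ketone.

Step 15
Reactants: 16 ring A keto allylsilane
Product: 17 methyl 6α-(tert-butyldimethylsilyloxy)-8α-hydroxy-13,14,15,16-tetranorlabd-11-en-18-oate (trans-decalin; 8β-Me; 9β-vinyl)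
Conditions: TiCl4, 2,6-di-tert-butyl-4-methylpyridine, CH2Cl2 (dilute), −78 °C; aq NaHCO3
Reagents that add atoms: none
Why: TiCl4 binds the C8 ketone, the C9 terminus of the allylsilane (γ to silicon) attacks C8 anti to the C12–Si bond (SE2'), and the β-silyl cation at C11 loses Me3SiCl to leave the C11=C12 vinyl group, which makes this an intramolecular Hosomi–Sakurai allylation of a ketone. Ring B closes as a six-membered carbocycle in a 6-exo mode with respect to both π bonds, since the carbonyl oxygen and C11 stay outside the new ring. C9 is set by the chair-like transition state built on the trans-diequatorial C5 and C10 tethers, in which the (E)-alkene places C11 equatorial (9β) away from the axial H5 and H7, so H9 ends up α. C8 is set by the size of the titanium-bound oxygen, which should take the equatorial (α) site away from the axial C10 methyl and leave the smaller C8 methyl axial (β). The step needs 1,2-addition without protodesilylation or loss of the β-silyloxy group, and this is secured by the hindered pyridine that removes HCl, by the low temperature, by the poorly chelating and poorly leaving OTBS group, and by esters that are too weak as electrophiles to compete. The 6α-OTBS group also helps, because H6 must sit anti to H5 between the two quaternary carbons, which fixes C7 in the rotamer that leads to ring B.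

Step 16
Reactants: 18 3-(trimethylsilyl)propynal
Product: 19 (R)-1-(trimethylsilyl)hex-5-en-1-yn-3-ol
Conditions: (+)-Ipc2BOMe (from (−)-α-pinene), allylMgBr, Et2O, 0 °C to rt; 18, −78 °C; ethanolamine
Reagents that add atoms: allylmagnesium bromide, C=CC[Mg]Br
Why: Brown allylboration through a chair Zimmerman–Traxler transition state, in which the isopinocampheyl groups direct allyl transfer to the aldehyde face that gives the (R)-carbinol (future C14), the sense known for benzaldehyde and enals with this antipode.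

Step 17
Reactants: 19 (R)-1-(trimethylsilyl)hex-5-en-1-yn-3-ol
Product: 20 (R)-3-(tert-butyldimethylsilyloxy)-1-(trimethylsilyl)hex-5-en-1-yne
Conditions: TBSCl, imidazole, DMF, rt
Reagents that add atoms: tert-butyldimethylsilyl chloride, CC(C)(C)[Si](C)(C)Cl
Why: Standard silyl ether protection keeps the C14 oxygen inert to zinc and copper reagents.

Step 18
Reactants: 20 (R)-3-(tert-butyldimethylsilyloxy)-1-(trimethylsilyl)hex-5-en-1-yne
Product: 21 (R)-3-(tert-butyldimethylsilyloxy)-5-(trimethylsilyl)pent-4-ynal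
Conditions: O3, CH2Cl2, −78 °C (Sudan red 7B end point); PPh3
Reagents that add atoms: ozone, [O-][O+]=O
Why: Ozonolysis with reductive work-up cleaves the terminal alkene much faster than the silylated alkyne and gives the C16 aldehyde.

Step 19
Reactants: 21 (R)-3-(tert-butyldimethylsilyloxy)-5-(trimethylsilyl)pent-4-ynal; 22 methyl propiolate
Product: 24 methyl (4S,6R)-6-(tert-butyldimethylsilyloxy)-4-hydroxy-8-(trimethylsilyl)octa-2,7-diynoate, via methylzinc acetylide 23 (not isolated)
Conditions: Me2Zn, (R,R)-ProPhenol (cat.), Ph3PO (cat.), toluene, 4 °C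
Reagents that add atoms: dimethylzinc, C[Zn]C (atoms stay only in 23)
Why: Catalytic asymmetric alkynylation of an aldehyde with a zinc propiolate, in which the dinuclear zinc–ProPhenol complex and not the remote C14 centre selects the aldehyde face and sets C16 as S (1,3-syn to C14–O).

Step 20
Reactants: 24 methyl (4S,6R)-6-(tert-butyldimethylsilyloxy)-4-hydroxy-8-(trimethylsilyl)octa-2,7-diynoate
Product: 26 (S)-5-[(R)-2-(tert-butyldimethylsilyloxy)-4-(trimethylsilyl)but-3-yn-1-yl]-4-methylfuran-2(5H)-one, via hydroxy (Z)-enoate 25 (not isolated)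
Conditions: MeLi, CuI, THF, −78 °C; aq NH4Cl
Reagents that add atoms: methyllithium, [Li]C
Why: Syn carbocupration (conjugate addition of Me2CuLi to the ynoate) places the ester cis to the carbinol carbon, so the C16 oxygen lactonises with retention to the 4-methylbutenolide.

Step 21
Reactants: 26 (S)-5-[(R)-2-(tert-butyldimethylsilyloxy)-4-(trimethylsilyl)but-3-yn-1-yl]-4-methylfuran-2(5H)-one
Product: 27 (S)-5-[(R)-2-hydroxybut-3-yn-1-yl]-4-methylfuran-2(5H)-one
Conditions: Bu4NF, AcOH, THF, 0 °C to rt
Reagents that add atoms: none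
Why: Fluoride desilylation removes the C-silyl and O-silyl groups together, and the acetic acid buffer prevents deprotonation at the acidic C16–H.

Step 22
Reactants: 27 (S)-5-[(R)-2-hydroxybut-3-yn-1-yl]-4-methylfuran-2(5H)-one
Product: 28 (S)-5-[(R)-2-hydroxy-3-iodobut-3-en-1-yl]-4-methylfuran-2(5H)-one
Conditions: NaI, Me3SiCl, H2O, MeCN, rt
Reagents that add atoms: sodium iodide, [Na+].[I-]
Why: Markovnikov hydroiodination of a terminal alkyne with HI made in the flask gives the 2-iodoalk-1-ene, as known for propargylic alcohols, without touching C14 or C16.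

Step 23
Reactants: 17 methyl 6α-(tert-butyldimethylsilyloxy)-8α-hydroxy-13,14,15,16-tetranorlabd-11-en-18-oate; 28 (S)-5-[(R)-2-hydroxy-3-iodobut-3-en-1-yl]-4-methylfuran-2(5H)-one
Product: 30 coupled (14R)-allylic alcohol (6α-OTBS; 8α-OH; C13=CH2; 16S butenolide), via B-alkyl-9-BBN borane 29 (not isolated)
Conditions: 9-BBN-H, THF, rt to 40 °C; then 28, Pd(dppf)Cl2 (cat.), AsPh3, Cs2CO3, DMF/H2O, rt
Reagents that add atoms: 9-borabicyclo[3.3.1]nonane, [H]B1C2CCCC1CCC2 (atoms stay only in 29)
Why: Anti-Markovnikov hydroboration of the monosubstituted alkene and B-alkyl Suzuki–Miyaura coupling form C12–C13 at room temperature, and the mild aqueous carbonate is expected to leave C16 and the free hydroxyl groups alone.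

Step 24
Reactants: 30 coupled (14R)-allylic alcohol
Product: 32 (14S)-hydroperoxide 6-O-TBS ether, via allylic mesylate 31 (not isolated)
Conditions: Ms2O, Et3N, CH2Cl2, −40 °C; then anhydrous H2O2 in Et2O, −40 to 0 °C
Reagents that add atoms: hydrogen peroxide, OO; methanesulfonic anhydride, CS(=O)(=O)OS(C)(=O)=O (atoms stay only in 31)
Why: Mesylation of the only free secondary alcohol and SN2 perhydrolysis of the allylic sulfonate by neutral H2O2 at low temperature invert C14 from R to S, the known way from sulfonates to secondary hydroperoxides.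

Step 25
Reactants: 32 (14S)-hydroperoxide 6-O-TBS ether
Product: 33 target CNP0324515.1
Conditions: aq HF, MeCN, 0 °C to rt
Reagents that add atoms: none
Why: Acidic fluoride desilylation, which hydroperoxides, the tertiary alcohol and the butenolide tolerate, frees the 6α-hydroxyl without touching any stereocentre.

**Compound list**

1 | dehydroabietic acid | CC(C)c1ccc2c(c1)CC[C@@H]1[C@]2(C)CCC[C@@]1(C)C(=O)O | starting material
2 | methyl dehydroabietate | CC(C)c1ccc2c(c1)CC[C@@H]1[C@]2(C)CCC[C@@]1(C)C(=O)OC | intermediate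
3 | methyl 7-oxoabieta-8,11,13-trien-18-oate | CC(C)c1ccc2c(c1)C(=O)C[C@@H]1[C@]2(C)CCC[C@@]1(C)C(=O)OC | intermediate
4 | methyl 7-hydroxyabieta-8,11,13-trien-18-oate (both C7 epimers) | CC(C)c1ccc2c(c1)C(O)C[C@@H]1[C@]2(C)CCC[C@@]1(C)C(=O)OC | intermediate
5 | methyl abieta-6,8,11,13-tetraen-18-oate | CC(C)c1ccc2c(c1)C=C[C@@H]1[C@]2(C)CCC[C@@]1(C)C(=O)OC | intermediate
6 | methyl 6α,7α-epoxyabieta-8,11,13-trien-18-oate | CC(C)c1ccc2c(c1)[C@@H]3O[C@@H]3[C@@H]1[C@]2(C)CCC[C@@]1(C)C(=O)OC | intermediate
7 | methyl 6α-hydroxyabieta-8,11,13-trien-18-oate | CC(C)c1ccc2c(c1)C[C@H](O)[C@@H]1[C@]2(C)CCC[C@@]1(C)C(=O)OC | intermediate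
8 | methyl 6α-(tert-butyldimethylsilyloxy)abieta-8,11,13-trien-18-oate | CC(C)c1ccc2c(c1)C[C@H](O[Si](C)(C)C(C)(C)C)[C@@H]1[C@]2(C)CCC[C@@]1(C)C(=O)OC | intermediate
9 | ring A diacid (C9 and C8 as CO2H, 6S-OTBS) | OC(=O)[C@@]1(C)CCC[C@@](C)(C(=O)OC)[C@@H]1[C@@H](O[Si](C)(C)C(C)(C)C)CC(=O)O | intermediate
10 | ring A C9 acid C8 methyl ester | OC(=O)[C@@]1(C)CCC[C@@](C)(C(=O)OC)[C@@H]1[C@@H](O[Si](C)(C)C(C)(C)C)CC(=O)OC | intermediate
11 | ring A C9 primary alcohol | OC[C@@]1(C)CCC[C@@](C)(C(=O)OC)[C@@H]1[C@@H](O[Si](C)(C)C(C)(C)C)CC(=O)OC | intermediate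
12 | ring A C9 aldehyde | O=C[C@@]1(C)CCC[C@@](C)(C(=O)OC)[C@@H]1[C@@H](O[Si](C)(C)C(C)(C)C)CC(=O)OC | intermediate
13 | ring A (E)-iodoalkene | I/C=C/[C@@]1(C)CCC[C@@](C)(C(=O)OC)[C@@H]1[C@@H](O[Si](C)(C)C(C)(C)C)CC(=O)OC | intermediate
14 | ring A (E)-allylsilane C8 methyl ester | C[Si](C)(C)C/C=C/[C@@]1(C)CCC[C@@](C)(C(=O)OC)[C@@H]1[C@@H](O[Si](C)(C)C(C)(C)C)CC(=O)OC | intermediate
15 | ring A (E)-allylsilane C8 Weinreb amide | C[Si](C)(C)C/C=C/[C@@]1(C)CCC[C@@](C)(C(=O)OC)[C@@H]1[C@@H](O[Si](C)(C)C(C)(C)C)CC(=O)N(C)OC | intermediate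
16 | ring A keto allylsilane (key-step precursor) | C[Si](C)(C)C/C=C/[C@@]1(C)CCC[C@@](C)(C(=O)OC)[C@@H]1[C@@H](O[Si](C)(C)C(C)(C)C)CC(C)=O | intermediate
17 | methyl 6α-(tert-butyldimethylsilyloxy)-8α-hydroxy-13,14,15,16-tetranorlabd-11-en-18-oate (key-step product) | C=C[C@@H]1[C@@]2(C)CCC[C@@](C)(C(=O)OC)[C@@H]2[C@@H](O[Si](C)(C)C(C)(C)C)C[C@@]1(C)O | intermediate
18 | 3-(trimethylsilyl)propynal | C[Si](C)(C)C#CC=O | starting material
19 | (R)-1-(trimethylsilyl)hex-5-en-1-yn-3-ol | C=CC[C@@H](O)C#C[Si](C)(C)C | intermediate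
20 | (R)-3-(tert-butyldimethylsilyloxy)-1-(trimethylsilyl)hex-5-en-1-yne | C=CC[C@@H](O[Si](C)(C)C(C)(C)C)C#C[Si](C)(C)C | intermediate
21 | (R)-3-(tert-butyldimethylsilyloxy)-5-(trimethylsilyl)pent-4-ynal | O=CC[C@@H](O[Si](C)(C)C(C)(C)C)C#C[Si](C)(C)C | intermediate
22 | methyl propiolate | C#CC(=O)OC | starting material
23 | (3-methoxy-3-oxoprop-1-ynyl)(methyl)zinc | C[Zn]C#CC(=O)OC | intermediate
24 | methyl (4S,6R)-6-(tert-butyldimethylsilyloxy)-4-hydroxy-8-(trimethylsilyl)octa-2,7-diynoate | COC(=O)C#C[C@@H](O)C[C@@H](O[Si](C)(C)C(C)(C)C)C#C[Si](C)(C)C | intermediate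
25 | methyl (2Z,4S,6R)-6-(tert-butyldimethylsilyloxy)-4-hydroxy-3-methyl-8-(trimethylsilyl)oct-2-en-7-ynoate | COC(=O)/C=C(C)\[C@@H](O)C[C@@H](O[Si](C)(C)C(C)(C)C)C#C[Si](C)(C)C | intermediate
26 | (S)-5-[(R)-2-(tert-butyldimethylsilyloxy)-4-(trimethylsilyl)but-3-yn-1-yl]-4-methylfuran-2(5H)-one | C[Si](C)(C)C#C[C@@H](C[C@@H]1OC(=O)C=C1C)O[Si](C)(C)C(C)(C)C | intermediate
27 | (S)-5-[(R)-2-hydroxybut-3-yn-1-yl]-4-methylfuran-2(5H)-one | C#C[C@@H](C[C@@H]1OC(=O)C=C1C)O | intermediate
28 | (S)-5-[(R)-2-hydroxy-3-iodobut-3-en-1-yl]-4-methylfuran-2(5H)-one | C=C(I)[C@@H](C[C@@H]1OC(=O)C=C1C)O | intermediate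
29 | B-alkyl-9-BBN borane from 17 (boron on C12) | C1CCC2CCCC1B2CC[C@@H]3[C@@]4(C)CCC[C@@](C)(C(=O)OC)[C@@H]4[C@@H](O[Si](C)(C)C(C)(C)C)C[C@@]3(C)O | intermediate
30 | coupled (14R)-allylic alcohol, 6-O-TBS | C=C(CC[C@@H]1[C@@]2(C)CCC[C@@](C)(C(=O)OC)[C@@H]2[C@@H](O[Si](C)(C)C(C)(C)C)C[C@@]1(C)O)[C@@H](C[C@@H]1OC(=O)C=C1C)O | intermediate
31 | (14R)-allylic mesylate, 6-O-TBS | C=C(CC[C@@H]1[C@@]2(C)CCC[C@@](C)(C(=O)OC)[C@@H]2[C@@H](O[Si](C)(C)C(C)(C)C)C[C@@]1(C)O)[C@@H](C[C@@H]1OC(=O)C=C1C)OS(C)(=O)=O | intermediate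
32 | (14S)-hydroperoxide, 6-O-TBS | C=C(CC[C@@H]1[C@@]2(C)CCC[C@@](C)(C(=O)OC)[C@@H]2[C@@H](O[Si](C)(C)C(C)(C)C)C[C@@]1(C)O)[C@H](C[C@@H]1OC(=O)C=C1C)OO | intermediate
33 | CNP0324515.1 | C=C(CC[C@@H]1[C@@]2(C)CCC[C@@](C)(C(=O)OC)[C@@H]2[C@@H](O)C[C@@]1(C)O)[C@H](C[C@@H]1OC(=O)C=C1C)OO | target

**Step count.** Total: 25 steps. Longest linear sequence: 18 steps (steps 1–15 and 23–25). The butenolide fragment takes 7 steps (steps 16–22).

**Steps most likely to fail**

**1. Step 15.**
- What may go wrong: poor facial selectivity at C8 (the complexed oxygen going axial), protodesilylation of the allylsilane, or β-elimination of the silyloxy group before ring closure.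
- Fallback, from 14 back to 17:
  - LiOH saponifies only the unhindered C8 ester of 14 to the C8 carboxylic acid F1.
  - 1-Chloro-N,N,2-trimethylprop-1-en-1-amine turns it into the C8 acid chloride F2.
  - SnCl4 at −78 °C closes the same C8–C9 bond by intramolecular acylation of the allylsilane to the 8-oxo-9β-vinyl decalin F3. Its C9 is epimerisable and should settle with the vinyl group equatorial.
  - Lombardo methylenation (Zn, CH2Br2, TiCl4) gives the 8(17)-exocyclic alkene F4.
  - One equivalent of mCPBA attacks this more electron-rich alkene from the α face, the β face being covered by the C10 methyl, to give the 8α,17-epoxide F5.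
  - LiEt3BH opens F5 at C17 to give 17.

**2. Step 24.**
- What may go wrong: allylic transposition (attack at the methylene terminus), ionisation with erosion of configuration at C14, or base-triggered peroxy-Michael closure onto the butenolide.
- Fallback, from 30 back to 32:
  - Mitsunobu displacement with 2-nitrobenzenesulfonylhydrazine (PPh3, diethyl azodicarboxylate, −30 °C) gives the N-allyl sulfonylhydrazine F6.
  - On warming, F6 loses sulfinic acid to give the allylic diazene F7.
  - Retro-ene loss of N2 from F7 shifts the double bond and gives the (13E)-trisubstituted alkene F8.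
  - A Schenck ene reaction (O2, tetraphenylporphyrin, hν, CH2Cl2, 0 °C) abstracts hydrogen on the more crowded side of the alkene, partly from the C13 methyl. It should give 32 beside its C14 epimer and the tertiary C13 hydroperoxide, from which 32 would be separated by HPLC.

**3. Step 8.**
- What may go wrong: benzylic C7–H oxidation outrunning arene cleavage and deactivating the ring, or loss of the silyl ether in the acidic aqueous medium.
- Fallback, from 8 back to 9: exhaustive ozonolysis (O3, CH2Cl2/MeOH, −78 °C to −20 °C) attacks the arene π bonds by cycloaddition and leaves benzylic C–H bonds alone. Alkaline H2O2 then cleaves the α-dicarbonyl fragments to the two carboxylic acids of 9. No new compound arises (F0).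

**Further compounds**

F1 | step 15 | C8 carboxylic acid of the ring A (E)-allylsilane | C[Si](C)(C)C/C=C/[C@@]1(C)CCC[C@@](C)(C(=O)OC)[C@@H]1[C@@H](O[Si](C)(C)C(C)(C)C)CC(=O)O
F2 | step 15 | C8 acid chloride of the ring A (E)-allylsilane | C[Si](C)(C)C/C=C/[C@@]1(C)CCC[C@@](C)(C(=O)OC)[C@@H]1[C@@H](O[Si](C)(C)C(C)(C)C)CC(=O)Cl
F3 | step 15 | methyl 6α-(tert-butyldimethylsilyloxy)-8-oxo-13,14,15,16,17-pentanorlabd-11-en-18-oate | C=C[C@@H]1[C@@]2(C)CCC[C@@](C)(C(=O)OC)[C@@H]2[C@@H](O[Si](C)(C)C(C)(C)C)CC1=O
F4 | step 15 | methyl 6α-(tert-butyldimethylsilyloxy)-13,14,15,16-tetranorlabda-8(17),11-dien-18-oate | C=C[C@@H]1[C@@]2(C)CCC[C@@](C)(C(=O)OC)[C@@H]2[C@@H](O[Si](C)(C)C(C)(C)C)CC1=C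
F5 | step 15 | methyl 6α-(tert-butyldimethylsilyloxy)-8α,17-epoxy-13,14,15,16-tetranorlabd-11-en-18-oate | C=C[C@@H]1[C@@]2(C)CCC[C@@](C)(C(=O)OC)[C@@H]2[C@@H](O[Si](C)(C)C(C)(C)C)C[C@]13CO3
F6 | step 24 | (14S)-N-allyl-N-(2-nitrophenylsulfonyl)hydrazine, 6-O-TBS | C=C(CC[C@@H]1[C@@]2(C)CCC[C@@](C)(C(=O)OC)[C@@H]2[C@@H](O[Si](C)(C)C(C)(C)C)C[C@@]1(C)O)[C@H](C[C@@H]1OC(=O)C=C1C)N(N)S(=O)(=O)c1ccccc1[N+](=O)[O-]
F7 | step 24 | (14S)-allylic diazene, 6-O-TBS | C=C(CC[C@@H]1[C@@]2(C)CCC[C@@](C)(C(=O)OC)[C@@H]2[C@@H](O[Si](C)(C)C(C)(C)C)C[C@@]1(C)O)[C@H](C[C@@H]1OC(=O)C=C1C)N=N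
F8 | step 24 | (13E)-trisubstituted alkene, 6-O-TBS | C/C(=C\C[C@@H]1OC(=O)C=C1C)CC[C@@H]2[C@@]3(C)CCC[C@@](C)(C(=O)OC)[C@@H]3[C@@H](O[Si](C)(C)C(C)(C)C)C[C@@]2(C)O
F0 | step 8 | none | none
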